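## Retrosynthetic overview

1. Target 33 comes from desilylation and LiOOH removal of an (R)-4-benzyloxazolidinone that masks the free acid. The prenyl group comes from a Stille coupling on an aryl iodide, made by ortho-iodination of the only free phenol.
2. The acyclic (2S,3S)-2-benzyl-3-arylsuccinate comes from hydrogenolysis of the benzylic C5–O bond of an all-trans 3-aryl-4-acyl-5-aryl-γ-butyrolactone. The 3,4-trans relationship in this ring is the anti (erythro) array of the target.
3. That lactone is the only ring formed and it is temporary (lactol first, then lactone). It arises from oxidative cleavage of a vinyl group (the masked CO2Me carbon) next to the aldol hydroxyl, then base equilibration of the α-aryl centre.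
4. The key C–C bond (benzylic carbon to C2) is made by an intermolecular Evans boron syn-aldol of an N-(3-arylpent-4-enoyl)oxazolidinone with 4-benzyloxybenzaldehyde.
5. The aldol donor comes from vinyl-cuprate addition to the N-cinnamoyl imide, which comes from p-coumaric acid.

Assumption: the SMILES is read as (2S,3S) in acid numbering; compounds 9, 10, 12–14 and 16–19 are carried as epimer mixtures at the aryl-bearing carbon (left undefined in their SMILES) because step 7 sets it.

## Route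

Step 1
Reactants: 1 (E)-4-hydroxycinnamic acid; 2 chlorotriisopropylsilane
Product: 4 (E)-3-[4-(triisopropylsilyloxy)phenyl]acrylic acid, via bis-silylated coumarate 3 (not isolated)
Conditions: TIPSCl (2.3 equiv), imidazole, DMF, rt; then K2CO3, THF/H2O, 0 °C; 1 M HCl
Reagents that add atoms: chlorotriisopropylsilane CC(C)[Si](Cl)(C(C)C)C(C)C
Why: Exhaustive silylation followed by selective hydrolysis works because the silyl ester is cleaved by mild aqueous carbonate far faster than the hindered aryl TIPS ether (protecting-group installation).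

Step 2
Reactants: 4 (E)-3-[4-(triisopropylsilyloxy)phenyl]acrylic acid; 5 (R)-4-benzyloxazolidin-2-one
Product: 7 (R)-4-benzyl-3-{(E)-3-[4-(triisopropylsilyloxy)phenyl]acryloyl}oxazolidin-2-one, via mixed pivalic anhydride 6 (not isolated)
Conditions: PivCl, Et3N, THF, −20 °C; then LiCl, 5, −20 °C → rt
Reagents that add atoms: (R)-4-benzyloxazolidin-2-one O=C1N[C@H](Cc2ccccc2)CO1
Why: In this mixed-anhydride N-acylation (LiCl/Et3N protocol) the oxazolidinone attacks the unhindered cinnamoyl carbonyl rather than the pivaloyl one, and no strong base is needed.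

Step 3
Reactants: 7 N-cinnamoyl imide; 8 vinylmagnesium bromide
Product: 10 (4R)-4-benzyl-3-{3-[4-(triisopropylsilyloxy)phenyl]pent-4-enoyl}oxazolidin-2-one (epimer mixture at the aryl-bearing carbon), via magnesium enolate 9 (not isolated)
Conditions: CuBr·SMe2, vinylMgBr, THF/Me2S, −40 °C; add 7, −40 → −15 °C; aq NH4Cl
Reagents that add atoms: vinylmagnesium bromide C=C[Mg]Br
Why: Organocopper 1,4-addition to the chelated N-enoyl oxazolidinone installs vinyl as a non-enolisable masked carboxyl carbon, and the configuration of the new benzylic centre is immaterial because step 7 resets it.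

Step 4 (key step)
Reactants: 10 pentenoyl imide; 11 4-(benzyloxy)benzaldehyde
Product: 14 (4R)-4-benzyl-3-{(2R)-2-[(R)-[4-(benzyloxy)phenyl](hydroxy)methyl]-3-[4-(triisopropylsilyloxy)phenyl]pent-4-enoyl}oxazolidin-2-one, via Z-boron enolate 12 (not isolated), via boron aldolate 13 (not isolated)
Conditions: n-Bu2BOTf, Et3N, CH2Cl2, 0 °C; 11, −78 → 0 °C; pH 7 buffer, MeOH, 30% H2O2, 0 °C
Reagents that add atoms: 4-(benzyloxy)benzaldehyde O=Cc1ccc(OCc2ccccc2)cc1
Why: In this Evans syn-aldol the Z-boron enolate of the only enolisable site reacts through a Zimmerman–Traxler chair on the face away from the benzyl group of the (R)-auxiliary, which sets the α-carbon (future C2 of the target, R here by CIP) and the carbinol carbon (R) with about >95:5 selectivity.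

Step 5
Reactants: 14 aldol adduct; 15 sodium periodate
Product: 18 (4R)-4-benzyl-3-{[(2R,3R)-2-[4-(benzyloxy)phenyl]-5-hydroxy-4-[4-(triisopropylsilyloxy)phenyl]tetrahydrofuran-3-yl]carbonyl}oxazolidin-2-one (lactol; mixture at C4 and C5), via triol 16 (not isolated), via hydroxy aldehyde 17 (not isolated)
Conditions: OsO4 (2 mol %), NaIO4, 2,6-lutidine, dioxane/H2O 3:1, rt
Reagents that add atoms: sodium periodate [Na+].[O-]I(=O)(=O)=O (oxygen, relayed by catalytic OsO4 O=[Os](=O)(=O)=O)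
Why: Lemieux–Johnson cleavage attacks only the terminal alkene, spares the electron-rich arenes, and gives an aldehyde that is trapped at once by the aldol hydroxyl as a five-membered lactol.

Step 6
Reactants: 18 lactol
Product: 19 (4R)-4-benzyl-3-{[(2R,3R)-2-[4-(benzyloxy)phenyl]-5-oxo-4-[4-(triisopropylsilyloxy)phenyl]tetrahydrofuran-3-yl]carbonyl}oxazolidin-2-one (mixture at C4)
Conditions: TEMPO (10 mol %), PhI(OAc)2, CH2Cl2, rt
Reagents that add atoms: none
Why: Oxoammonium (TEMPO/BAIB) oxidation converts the lactol into the γ-lactone under neutral conditions that leave the imide, silyl ether and benzyl ether untouched.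

Step 7
Reactants: 19 lactone epimer mixture
Product: 20 (4R)-4-benzyl-3-{[(2R,3R,4S)-2-[4-(benzyloxy)phenyl]-5-oxo-4-[4-(triisopropylsilyloxy)phenyl]tetrahydrofuran-3-yl]carbonyl}oxazolidin-2-one (all-trans)
Conditions: DBU (0.1 equiv), CH2Cl2, rt, NMR control; recrystallise
Reagents that add atoms: none
Why: Base-mediated thermodynamic epimerisation of the acidic α-aryl lactone C–H funnels both epimers into the all-trans lactone, so the aldol-derived centres dictate the (S) configuration of the aryl-bearing carbon, while A(1,3) strain keeps the imide α-C–H inert.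

Step 8
Reactants: 20 all-trans lactone
Product: 22 (2S,3S)-4-[(4R)-4-benzyl-2-oxooxazolidin-3-yl]-3-(4-hydroxybenzyl)-4-oxo-2-[4-(triisopropylsilyloxy)phenyl]butanoic acid, via debenzylated lactone 21 (not isolated)
Conditions: H2 (4 bar), 10% Pd/C, EtOAc/AcOH 4:1, rt → 40 °C
Reagents that add atoms: none
Why: Catalytic hydrogenolysis cleaves both benzylic C–O bonds (the benzyl ether and the p-oxygenated benzylic lactone C–O), which erases the carbinol centre and leaves the two C–H stereocentres untouched (the former R centre is now S only through a CIP priority change).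

Step 9
Reactants: 22 acid; 23 trimethylsilyldiazomethane
Product: 24 methyl (2S,3S)-4-[(4R)-4-benzyl-2-oxooxazolidin-3-yl]-3-(4-hydroxybenzyl)-4-oxo-2-[4-(triisopropylsilyloxy)phenyl]butanoate
Conditions: TMSCHN2 (1.1 equiv), toluene/MeOH 4:1, 0 °C
Reagents that add atoms: trimethylsilyldiazomethane C[Si](C)(C)C=[N+]=[N-]
Why: Diazoalkane esterification is base-free, so the α-aryl centre cannot epimerise, and the carboxylic acid reacts far faster than the phenol.

Step 10
Reactants: 24 phenol; 25 N-iodosuccinimide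
Product: 26 methyl (2S,3S)-4-[(4R)-4-benzyl-2-oxooxazolidin-3-yl]-3-(4-hydroxy-3-iodobenzyl)-4-oxo-2-[4-(triisopropylsilyloxy)phenyl]butanoate
Conditions: NIS (1.0 equiv), TsOH·H2O (10 mol %), MeCN, 0 °C → rt, dark
Reagents that add atoms: N-iodosuccinimide O=C1CCC(=O)N1I
Why: Electrophilic aromatic iodination takes place on the only free, para-blocked phenol at one of its two equivalent ortho positions, because the TIPS-shielded aryl ether and the plain phenyl ring are much less reactive.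

Step 11
Reactants: 26 iodophenol; 2 chlorotriisopropylsilane
Product: 27 methyl (2S,3S)-4-[(4R)-4-benzyl-2-oxooxazolidin-3-yl]-3-[3-iodo-4-(triisopropylsilyloxy)benzyl]-4-oxo-2-[4-(triisopropylsilyloxy)phenyl]butanoate
Conditions: TIPSCl, imidazole, DMF, rt
Reagents that add atoms: chlorotriisopropylsilane CC(C)[Si](Cl)(C(C)C)C(C)C
Why: Silyl protection of the acidic o-iodophenol under imidazole is too weakly basic to epimerise the ester, and it removes the free OH before the Pd step and the basic peroxide step.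

Step 12
Reactants: 27 aryl iodide; 28 tributyl(3-methylbut-2-en-1-yl)stannane
Product: 29 methyl (2S,3S)-4-[(4R)-4-benzyl-2-oxooxazolidin-3-yl]-3-[3-(3-methylbut-2-en-1-yl)-4-(triisopropylsilyloxy)benzyl]-4-oxo-2-[4-(triisopropylsilyloxy)phenyl]butanoate
Conditions: Pd(PPh3)4 (5 mol %), degassed DMF, 80 °C; chromatography on K2CO3/silica
Reagents that add atoms: tributyl(3-methylbut-2-en-1-yl)stannane CCCC[Sn](CCCC)(CCCC)CC=C(C)C
Why: Stille coupling is neutral and so safe for the epimerisable ester, and reductive elimination from the aryl(prenyl)palladium species occurs at the less hindered allyl terminus to give the linear prenyl arene.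

Step 13
Reactants: 29 prenylated imide; 30 hydrogen peroxide
Product: 32 (2S,3S)-4-methoxy-2-[3-(3-methylbut-2-en-1-yl)-4-(triisopropylsilyloxy)benzyl]-4-oxo-3-[4-(triisopropylsilyloxy)phenyl]butanoic acid, via peroxy acid 31 (not isolated)
Conditions: LiOH, 30% H2O2, THF/H2O 3:1, 0 °C; aq Na2SO3; 1 M HCl to pH 3 at 0 °C
Reagents that add atoms: hydrogen peroxide OO
Why: Evans LiOOH cleavage attacks the exocyclic imide carbonyl selectively over the hindered methyl ester at 0 °C, the unactivated prenyl alkene is inert to nucleophilic peroxide, and the short cold exposure does not epimerise the tertiary α-aryl C–H.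

Step 14
Reactants: 32 bis-silyl acid
Product: 33 asperteretal G2 = (2S,3S)-2-[4-hydroxy-3-(3-methylbut-2-en-1-yl)benzyl]-3-(4-hydroxyphenyl)-4-methoxy-4-oxobutanoic acid
Conditions: TBAF, AcOH (1:1, 3 equiv each), THF, 0 °C; pH 3–4 work-up
Reagents that add atoms: none
Why: Acetic-acid-buffered fluoride desilylation removes both aryl TIPS ethers within minutes without acid (no chroman formation from the o-prenylphenol) and without free base (no epimerisation or ester hydrolysis).

## Compound list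

1 | (E)-4-hydroxycinnamic acid | OC(=O)/C=C/c1ccc(O)cc1 | starting material
2 | chlorotriisopropylsilane | CC(C)[Si](Cl)(C(C)C)C(C)C | starting material
3 | triisopropylsilyl (E)-3-[4-(triisopropylsilyloxy)phenyl]acrylate | CC(C)[Si](C(C)C)(C(C)C)OC(=O)/C=C/c1ccc(O[Si](C(C)C)(C(C)C)C(C)C)cc1 | intermediate
4 | (E)-3-[4-(triisopropylsilyloxy)phenyl]acrylic acid | OC(=O)/C=C/c1ccc(O[Si](C(C)C)(C(C)C)C(C)C)cc1 | intermediate
5 | (R)-4-benzyloxazolidin-2-one | O=C1N[C@H](Cc2ccccc2)CO1 | starting material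
6 | mixed anhydride of 4 with pivalic acid | CC(C)(C)C(=O)OC(=O)/C=C/c1ccc(O[Si](C(C)C)(C(C)C)C(C)C)cc1 | intermediate
7 | (R)-4-benzyl-3-{(E)-3-[4-(triisopropylsilyloxy)phenyl]acryloyl}oxazolidin-2-one | O=C(/C=C/c1ccc(O[Si](C(C)C)(C(C)C)C(C)C)cc1)N1[C@H](Cc2ccccc2)COC1=O | intermediate
8 | vinylmagnesium bromide | C=C[Mg]Br | starting material
9 | bromomagnesium (Z)-enolate of 10 | C=CC(c1ccc(O[Si](C(C)C)(C(C)C)C(C)C)cc1)/C=C(\O[Mg]Br)N1[C@H](Cc2ccccc2)COC1=O | intermediate
10 | (4R)-4-benzyl-3-{3-[4-(triisopropylsilyloxy)phenyl]pent-4-enoyl}oxazolidin-2-one (epimers at acyl C3) | C=CC(c1ccc(O[Si](C(C)C)(C(C)C)C(C)C)cc1)CC(=O)N1[C@H](Cc2ccccc2)COC1=O | intermediate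
11 | 4-(benzyloxy)benzaldehyde | O=Cc1ccc(OCc2ccccc2)cc1 | starting material
12 | (Z)-di-n-butylboron enolate of 10 | C=CC(c1ccc(O[Si](C(C)C)(C(C)C)C(C)C)cc1)/C=C(\OB(CCCC)CCCC)N1[C@H](Cc2ccccc2)COC1=O | intermediate
13 | di-n-butylboron aldolate of 14 | C=CC(c1ccc(O[Si](C(C)C)(C(C)C)C(C)C)cc1)[C@H]([C@@H](OB(CCCC)CCCC)c1ccc(OCc2ccccc2)cc1)C(=O)N1[C@H](Cc2ccccc2)COC1=O | intermediate
14 | syn-aldol adduct, acyl C2 (R), carbinol (R), auxiliary (R) | C=CC(c1ccc(O[Si](C(C)C)(C(C)C)C(C)C)cc1)[C@H]([C@@H](O)c1ccc(OCc2ccccc2)cc1)C(=O)N1[C@H](Cc2ccccc2)COC1=O | intermediate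
15 | sodium periodate | [Na+].[O-]I(=O)(=O)=O | starting material
16 | triol from dihydroxylation of the vinyl group of 14 | OCC(O)C(c1ccc(O[Si](C(C)C)(C(C)C)C(C)C)cc1)[C@H]([C@@H](O)c1ccc(OCc2ccccc2)cc1)C(=O)N1[C@H](Cc2ccccc2)COC1=O | intermediate
17 | open-chain γ-hydroxy α-aryl aldehyde | O=CC(c1ccc(O[Si](C(C)C)(C(C)C)C(C)C)cc1)[C@H]([C@@H](O)c1ccc(OCc2ccccc2)cc1)C(=O)N1[C@H](Cc2ccccc2)COC1=O | intermediate
18 | lactol, (2R,3R)-2-aryl-3-acyl-4-aryl-5-hydroxytetrahydrofuran | OC1O[C@@H](c2ccc(OCc3ccccc3)cc2)[C@H](C(=O)N2[C@H](Cc3ccccc3)COC2=O)C1c4ccc(O[Si](C(C)C)(C(C)C)C(C)C)cc4 | intermediate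
19 | γ-lactone, mixture at the α-aryl carbon | O=C1O[C@@H](c2ccc(OCc3ccccc3)cc2)[C@H](C(=O)N2[C@H](Cc3ccccc3)COC2=O)C1c4ccc(O[Si](C(C)C)(C(C)C)C(C)C)cc4 | intermediate
20 | all-trans (2R,3R,4S)-γ-lactone | O=C1O[C@@H](c2ccc(OCc3ccccc3)cc2)[C@H](C(=O)N2[C@H](Cc3ccccc3)COC2=O)[C@H]1c4ccc(O[Si](C(C)C)(C(C)C)C(C)C)cc4 | intermediate
21 | O-debenzylated all-trans lactone | O=C1O[C@@H](c2ccc(O)cc2)[C@H](C(=O)N2[C@H](Cc3ccccc3)COC2=O)[C@H]1c4ccc(O[Si](C(C)C)(C(C)C)C(C)C)cc4 | intermediate
22 | (2S,3S)-4-[(4R)-4-benzyl-2-oxooxazolidin-3-yl]-3-(4-hydroxybenzyl)-4-oxo-2-[4-(triisopropylsilyloxy)phenyl]butanoic acid | OC(=O)[C@H](c1ccc(O[Si](C(C)C)(C(C)C)C(C)C)cc1)[C@H](Cc1ccc(O)cc1)C(=O)N1[C@H](Cc2ccccc2)COC1=O | intermediate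
23 | trimethylsilyldiazomethane | C[Si](C)(C)C=[N+]=[N-] | starting material
24 | methyl ester of 22 | COC(=O)[C@H](c1ccc(O[Si](C(C)C)(C(C)C)C(C)C)cc1)[C@H](Cc1ccc(O)cc1)C(=O)N1[C@H](Cc2ccccc2)COC1=O | intermediate
25 | N-iodosuccinimide | O=C1CCC(=O)N1I | starting material
26 | 3-iodo-4-hydroxybenzyl compound | COC(=O)[C@H](c1ccc(O[Si](C(C)C)(C(C)C)C(C)C)cc1)[C@H](Cc1ccc(O)c(I)c1)C(=O)N1[C@H](Cc2ccccc2)COC1=O | intermediate
27 | bis-TIPS aryl iodide | COC(=O)[C@H](c1ccc(O[Si](C(C)C)(C(C)C)C(C)C)cc1)[C@H](Cc1ccc(O[Si](C(C)C)(C(C)C)C(C)C)c(I)c1)C(=O)N1[C@H](Cc2ccccc2)COC1=O | intermediate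
28 | tributyl(3-methylbut-2-en-1-yl)stannane | CCCC[Sn](CCCC)(CCCC)CC=C(C)C | starting material
29 | prenylated bis-TIPS imide | COC(=O)[C@H](c1ccc(O[Si](C(C)C)(C(C)C)C(C)C)cc1)[C@H](Cc1ccc(O[Si](C(C)C)(C(C)C)C(C)C)c(CC=C(C)C)c1)C(=O)N1[C@H](Cc2ccccc2)COC1=O | intermediate
30 | hydrogen peroxide | OO | starting material
31 | peroxy acid from imide cleavage | COC(=O)[C@H](c1ccc(O[Si](C(C)C)(C(C)C)C(C)C)cc1)[C@H](Cc1ccc(O[Si](C(C)C)(C(C)C)C(C)C)c(CC=C(C)C)c1)C(=O)OO | intermediate
32 | (2S,3S) bis-TIPS half-ester acid | COC(=O)[C@H](c1ccc(O[Si](C(C)C)(C(C)C)C(C)C)cc1)[C@H](Cc1ccc(O[Si](C(C)C)(C(C)C)C(C)C)c(CC=C(C)C)c1)C(=O)O | intermediate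
33 | asperteretal G2, (2S,3S) | COC(=O)[C@H](c1ccc(O)cc1)[C@H](Cc1ccc(O)c(CC=C(C)C)c1)C(=O)O | target

## Step count and risks

Total step count: 14. Longest linear sequence: 14 steps, from 1 to 33. All other partners are purchased.

**Step 7 (DBU equilibration).** DBU could also remove the proton α to the imide and expel the benzylic carboxylate by E1cB ring opening. The fallback sets out from lactol 18 and comes back at 20.
- Lactol 18 is stirred with Et3N in CH2Cl2.
- Ring–chain tautomerism exposes the α-aryl aldehyde 17, whose C–H is far more acidic than the imide C–H, so this weak base equilibrates the material to the 3,4-trans lactol F1.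
- The same TEMPO/PhI(OAc)2 oxidation then gives 20 directly, and the lactone never meets a base.

**Step 8 (hydrogenolytic lactone opening).** The reaction may stall at the debenzylated lactone 21. The fallback sets out from 20 and comes back at 24.
- Ionic hydrogenation (Et3SiH, TFA/CH2Cl2, rt) ionises the p-benzyloxybenzylic C–O bond, and hydride capture gives the O-benzyl acid F2.
- TMSCHN2 converts it into the O-benzyl methyl ester F3.
- An ordinary O-debenzylation (H2 1 atm, Pd/C, EtOAc) delivers 24.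

**Step 12 (Stille prenylation).** Risks are γ-transfer (reverse prenyl) and slow coupling next to the OTIPS group. The fallback sets out from 27 and comes back at 29.
- Pd-catalysed coupling with allyltributylstannane, which has no regiochemical ambiguity, gives the 3-allyl arene F4.
- Cross-metathesis with excess 2-methylbut-2-ene (Grubbs II, CH2Cl2, 40 °C) builds the trisubstituted alkene of 29.

## Further compounds

F1 | step 7 | (4R)-4-benzyl-3-{[(2R,3R,4S)-2-[4-(benzyloxy)phenyl]-5-hydroxy-4-[4-(triisopropylsilyloxy)phenyl]tetrahydrofuran-3-yl]carbonyl}oxazolidin-2-one (3,4-trans lactol, anomers) | OC1O[C@@H](c2ccc(OCc3ccccc3)cc2)[C@H](C(=O)N2[C@H](Cc3ccccc3)COC2=O)[C@H]1c4ccc(O[Si](C(C)C)(C(C)C)C(C)C)cc4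
F2 | step 8 | (2S,3S)-4-[(4R)-4-benzyl-2-oxooxazolidin-3-yl]-3-[4-(benzyloxy)benzyl]-4-oxo-2-[4-(triisopropylsilyloxy)phenyl]butanoic acid | OC(=O)[C@H](c1ccc(O[Si](C(C)C)(C(C)C)C(C)C)cc1)[C@H](Cc1ccc(OCc2ccccc2)cc1)C(=O)N1[C@H](Cc2ccccc2)COC1=O
F3 | step 8 | methyl ester of F2 | COC(=O)[C@H](c1ccc(O[Si](C(C)C)(C(C)C)C(C)C)cc1)[C@H](Cc1ccc(OCc2ccccc2)cc1)C(=O)N1[C@H](Cc2ccccc2)COC1=O
F4 | step 12 | methyl (2S,3S)-3-[3-allyl-4-(triisopropylsilyloxy)benzyl]-4-[(4R)-4-benzyl-2-oxooxazolidin-3-yl]-4-oxo-2-[4-(triisopropylsilyloxy)phenyl]butanoate | COC(=O)[C@H](c1ccc(O[Si](C(C)C)(C(C)C)C(C)C)cc1)[C@H](Cc1ccc(O[Si](C(C)C)(C(C)C)C(C)C)c(CC=C)c1)C(=O)N1[C@H](Cc2ccccc2)COC1=O
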